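Everything rests on cutting the C8–C9 bond of cyclobutane B. C9 is the gamma carbon of butenolide D and C8 the alpha carbon of a C7 ketone, so both are nucleophilic as enol derivatives and are held 1,4 by the C3–C4 bond. One anodic oxidation couples them: it closes ring B, sets C8 and C9, and releases lactone D and the C7 ketone. The substrate is a ring A-fused 2-silyloxyfuran whose quaternary C3 carries ring C as a TIPS enol ether (C7=C8). It is assembled from two cyclopentenones by a Mukaiyama–Michael addition that fixes C3 and C4, followed by annulation of the furanone onto the ring A ketone.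

Key step: step 11

Remark (numbering): atoms are numbered along the target SMILES: C1 (OTig), C2, C3 (Me), C4, C5 (OAc), C6, C7 (Me, OH), C8, C9, O10, C11 (C=O), C12, C13, C14 (CH2OAc); ring A = C1-C2-C3-C9-C13, ring B = C3-C4-C8-C9, ring C = C4-C5-C6-C7-C8, ring D = C9-O10-C11-C12-C13.
Remark (enol ether): a C7 ketone has CH2 groups on both sides and a C6 enolate would expel the C5 acetate, so the C7=C8 enol ether is made regiospecifically in the Michael step as a robust TIPS enol ether and carried to the key step.
Remark (C1 oxygen): ring D is built through a C13 enolate that has the C1 oxygen in the beta position, where an ester would be eliminated; C1 therefore stays a TBS ether through the key step and the tiglate is attached last, which also keeps a second reactive alkene out of the radical hydration.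
Assumption: 3, 8 and 22 are bought; 3 is otherwise available from 1 by silylation, deacetylation and oxidation.

Step 1
Reactants: 1 (1R,4S)-cis-4-acetoxycyclopent-2-en-1-ol
Product: 2 (S)-4-acetoxycyclopent-2-en-1-one
Conditions: Dess–Martin periodinane, CH2Cl2, 0 °C to rt
Reagents that add atoms: none
Why: Dess–Martin oxidation of the allylic alcohol leaves the acetoxy stereocenter (later C5) untouched and gives the enone that supplies C4–C8.

Step 2
Reactants: 3 (R)-4-(tert-butyldimethylsilyloxy)cyclopent-2-en-1-one
Product: 4 (R)-4-(tert-butyldimethylsilyloxy)-2-iodocyclopent-2-en-1-one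
Conditions: I2, pyridine, CH2Cl2, 0 °C to rt
Reagents that add atoms: iodine, II
Why: Alpha-iodination of the enone by the iodine–pyridine method (conjugate addition of pyridine, iodination of the enolate, loss of pyridine) is routine for 4-silyloxycyclopentenones and does not touch the C1 stereocenter.

Step 3
Reactants: 4 (R)-4-(tert-butyldimethylsilyloxy)-2-iodocyclopent-2-en-1-one
Product: 5 (R)-4-(tert-butyldimethylsilyloxy)-2-methylcyclopent-2-en-1-one
Conditions: Me4Sn, PdCl2(PhCN)2 (cat.), AsPh3, CuI (cat.), NMP, 80 °C
Reagents that add atoms: tetramethylstannane, C[Sn](C)(C)C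
Why: Stille coupling under base-free, copper-accelerated conditions puts the C3 methyl group in place without risk of beta-elimination of the silyloxy group.

Step 4
Reactants: 5 (R)-4-(tert-butyldimethylsilyloxy)-2-methylcyclopent-2-en-1-one
Product: 6 (4S)-4-(tert-butyldimethylsilyloxy)-2-methyl-1-(triisopropylsilyloxy)cyclopent-1-ene
Conditions: iPr3SiH, Pt2[(CH2=CHSiMe2)2O]3 (Karstedt catalyst, cat.), toluene, 60 °C
Reagents that add atoms: triisopropylsilane, CC(C)[SiH](C(C)C)C(C)C
Why: Platinum-catalysed 1,4-hydrosilylation delivers hydride to C2 and silicon to oxygen, which gives the tetrasubstituted C9=C3 enol ether regiospecifically, something enolisation of the saturated ketone could not guarantee.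

Step 5
Reactants: 6 (4S)-4-(tert-butyldimethylsilyloxy)-2-methyl-1-(triisopropylsilyloxy)cyclopent-1-ene; 2 (S)-4-acetoxycyclopent-2-en-1-one
Product: 7 Michael adduct (ring A C9 ketone with quaternary C3 bonded to C4 of the ring C TIPS enol ether)
Conditions: Tf2NH (5 mol%), CH2Cl2, −78 °C; Et3N quench
Reagents that add atoms: none
Why: Mukaiyama–Michael addition with silyl transfer, in which the silylated enone is attacked at C4 anti to the C5 acetate and the enol ether reacts at C3 anti to the C1 silyloxy group, so that C3 and C4 are set in the relative configuration that later forces syn fusion, while the TIPS group ends on the ring C enolate and fixes the C7=C8 enol ether.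

Step 6
Reactants: 7 Michael adduct; 8 ethyl glyoxylate
Product: 11 alkylidene keto ester (C13=C12H–CO2Et with the ester trans to the C9 carbonyl), via aldol adduct 9 (not isolated), via mesylate 10 (not isolated)
Conditions: LiN(SiMe3)2, THF, −78 °C; 8; then MsCl, Et3N, −78 to 0 °C
Reagents that add atoms: none
Why: Aldol condensation in which the ketone can only enolise toward C13 because C3 is quaternary, the lithium enolate adds to the reactive aldehyde in the cold before the beta silyloxy group can leave, and mesylation with E1cB loss gives the conjugated alkylidene ester, the enol ether and the acetate being inert to this amide base at −78 °C.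

Step 7
Reactants: 11 alkylidene keto ester
Product: 12 allylic alcohol (C9 carbinol, ester trans to C9)
Conditions: NaBH4, CeCl3·7H2O, MeOH/THF, −78 °C
Reagents that add atoms: none
Why: Luche reduction attacks only the conjugated ketone in 1,2 fashion, and the configuration created at C9 is of no consequence because C9 becomes trigonal again in step 10.

Step 8
Reactants: 12 allylic alcohol
Product: 14 bicyclic butenolide (O10–C11(=O)–C12H=C13 fused to ring A, C9–H), via ester-cis isomer 13 (not isolated)
Conditions: hν (254 nm), MeCN, rt
Reagents that add atoms: none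
Why: Photoisomerisation of the alkylidene ester moves the ester to the C9 side, where it lactonises with the C9 hydroxyl and is thereby drained irreversibly from the photoequilibrium.

Step 9
Reactants: 14 bicyclic butenolide
Product: 15 C12-hydroxymethyl lactone
Conditions: LiN(SiMe3)2, THF, −78 °C; CH2O (monomer in THF); AcOH, −78 °C
Reagents that add atoms: formaldehyde, C=O
Why: Aldol reaction of a butenolide dienolate, in which gamma deprotonation gives the aromatic lithium furanolate and formaldehyde is taken up at the alpha carbon C12 because the gamma carbon C9 is shielded by the adjacent quaternary C3.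

Step 10
Reactants: 15 C12-hydroxymethyl lactone
Product: 16 key-step substrate (2-triisopropylsilyloxyfuran fused to ring A, C14 OTIPS, C1 OTBS, ring C TIPS enol ether, C5 OAc)
Conditions: iPr3SiOTf, Et3N, CH2Cl2, −78 to 0 °C
Reagents that add atoms: triisopropylsilyl trifluoromethanesulfonate, CC(C)[Si](OS(=O)(=O)C(F)(F)F)(C(C)C)C(C)C
Why: Silyl triflate and amine silylate the primary alcohol and convert the lactone by soft enolisation into the aromatic 2-silyloxyfuran, the C14 silyl ether being a poor enough leaving group to stay on this electron-rich ring.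

Step 11
Reactants: 16 key-step substrate
Product: 17 tetracyclic C7 ketone (rings A–D closed, C1 OTBS, C5 OAc, C14 OTIPS)
Conditions: undivided cell, reticulated vitreous carbon anode, Pt cathode, constant current (2.2 F/mol), LiClO4 (0.1 M), 2,6-lutidine, MeOH/CH2Cl2 1:9, 2 mM substrate, 0 °C
Reagents that add atoms: none
Why: Proposed new method: the anode removes one electron from the silyloxyfuran, C8 of the enol ether bonds to C9 of the radical cation, the silylated carbonyl cation at C7 gives its silyl group to methanol, and the remaining oxygen-stabilised allyl radical is oxidised again and loses the second silyl group, so that lactone and ketone appear and the closure cannot revert. The closest known reactions are anodic couplings of furans with silyl enol ethers that close six- and seven-membered rings and oxidative couplings of silyl bis-enol ethers to 1,4-dicarbonyl compounds. Ring B closes in the 4-exo mode. C9 can bond only on the face of ring A that carries C4 and C8 only on the face of ring C that carries C3, so both new centers are fixed by cis fusion of the five-membered rings, and the syn arrangement follows from the C3/C4 configuration of step 5 (C2 eclipses C5, the methyl group eclipses H4). The step needs oxidation of the furan before the enol ether and intramolecular capture ahead of methanol addition or dimerisation; the lower oxidation potential of the silyloxyfuran, the 1,4 spacing enforced by the C3–C4 bond with angle compression at quaternary C3, high dilution and a small methanol content are relied on for this.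

Step 12
Reactants: 17 tetracyclic C7 ketone
Product: 18 C7 exocyclic methylene compound
Conditions: Zn, CH2Br2, TiCl4, THF; then 17, CH2Cl2, 0 °C to rt
Reagents that add atoms: dibromomethane, BrCBr
Why: Takai–Lombardo methylenation is non-basic and selective for ketones over esters and lactones, so the beta-acetoxy ketone is converted without elimination of acetate or epimerisation at C8.

Step 13
Reactants: 18 C7 exocyclic methylene compound
Product: 19 C7 tertiary alcohol (OH on the convex face)
Conditions: Co(acac)2 (cat.), PhSiH3, O2 (5 atm), iPrOH, 0 °C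
Reagents that add atoms: dioxygen, O=O
Why: Mukaiyama hydration, in which hydrogen atom transfer to the terminal carbon gives the tertiary C7 radical and dioxygen captures it on the convex face of the ring B/ring C unit, cis to H8 and the C5 acetate, with high oxygen pressure and low temperature chosen so that capture outruns opening of the neighbouring cyclobutane and with no other reactive alkene present.

Step 14
Reactants: 19 C7 tertiary alcohol
Product: 20 triol (free OH at C1, C7, C14)
Conditions: HF·pyridine, pyridine, THF, 0 °C to rt
Reagents that add atoms: none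
Why: Fluoride-mediated desilylation under buffered conditions frees the C1 and C14 hydroxyls while acetate, lactone and tertiary alcohol stay intact.

Step 15
Reactants: 20 triol
Product: 21 C14 acetate
Conditions: AcCl, 2,4,6-collidine, CH2Cl2, −78 °C
Reagents that add atoms: acetyl chloride, CC(Cl)=O
Why: Selective acylation, since at low temperature with a hindered pyridine base acetyl chloride reacts with the primary allylic C14 hydroxyl much faster than with the secondary C1 or the tertiary C7 hydroxyl.

Step 16
Reactants: 21 C14 acetate; 22 tigloyl chloride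
Product: 23 target CNP0210373.1
Conditions: pyridine, DMAP (cat.), CH2Cl2, 0 °C to rt
Reagents that add atoms: none
Why: DMAP-catalysed esterification of the secondary C1 alcohol with the acid chloride, the tertiary C7 alcohol being too hindered to react and the tiglate being the stable alkene isomer.

Compound list
1 | (1R,4S)-cis-4-acetoxycyclopent-2-en-1-ol | CC(=O)O[C@H]1C[C@@H](O)C=C1 | starting material
2 | (S)-4-acetoxycyclopent-2-en-1-one | CC(=O)O[C@H]1CC(=O)C=C1 | intermediate
3 | (R)-4-(tert-butyldimethylsilyloxy)cyclopent-2-en-1-one | CC(C)(C)[Si](C)(C)O[C@@H]1CC(=O)C=C1 | starting material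
4 | (R)-4-(tert-butyldimethylsilyloxy)-2-iodocyclopent-2-en-1-one | CC(C)(C)[Si](C)(C)O[C@@H]1CC(=O)C(I)=C1 | intermediate
5 | (R)-4-(tert-butyldimethylsilyloxy)-2-methylcyclopent-2-en-1-one | CC(C)(C)[Si](C)(C)O[C@@H]1CC(=O)C(C)=C1 | intermediate
6 | (4S)-4-(tert-butyldimethylsilyloxy)-2-methyl-1-(triisopropylsilyloxy)cyclopent-1-ene (silyloxy carbon arranged in space as in 5; the letter changes only through the priority rules) | CC1=C(O[Si](C(C)C)(C(C)C)C(C)C)C[C@@H](O[Si](C)(C)C(C)(C)C)C1 | intermediate
7 | Michael adduct: cyclopentanone ring A (C9=O, C1 OTBS, quaternary C3 with methyl) bonded from C3 to C4 of 3-acetoxy-1-(triisopropylsilyloxy)cyclopent-1-ene (C7=C8 enol ether, C5 OAc); C3–C4 bond trans to C1 OTBS and trans to C5 OAc; C1, C3, C4, C5 as in 23 | CC(C)(C)[Si](C)(C)O[C@H]1C[C@](C)([C@@H]2[C@@H](OC(C)=O)CC(O[Si](C(C)C)(C(C)C)C(C)C)=C2)C(=O)C1 | intermediate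
8 | ethyl glyoxylate | CCOC(=O)C=O | starting material
9 | aldol adduct: 7 with CH(OH)CO2Et on C13 (mixture at C12 and C13) | CC(C)(C)[Si](C)(C)O[C@H]1C[C@](C)([C@@H]2[C@@H](OC(C)=O)CC(O[Si](C(C)C)(C(C)C)C(C)C)=C2)C(=O)C1C(O)C(=O)OCC | intermediate
10 | mesylate of 9 | CC(C)(C)[Si](C)(C)O[C@H]1C[C@](C)([C@@H]2[C@@H](OC(C)=O)CC(O[Si](C(C)C)(C(C)C)C(C)C)=C2)C(=O)C1C(OS(C)(=O)=O)C(=O)OCC | intermediate
11 | alkylidene keto ester: 7 with C13=C12H–CO2Et, ester trans to the C9 carbonyl (E) | CC(C)(C)[Si](C)(C)O[C@H]1C[C@](C)([C@@H]2[C@@H](OC(C)=O)CC(O[Si](C(C)C)(C(C)C)C(C)C)=C2)C(=O)/C1=C/C(=O)OCC | intermediate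
12 | allylic alcohol: C9 carbinol of 11 (both C9 epimers), ester trans to C9 | CC(C)(C)[Si](C)(C)O[C@H]1C[C@](C)([C@@H]2[C@@H](OC(C)=O)CC(O[Si](C(C)C)(C(C)C)C(C)C)=C2)C(O)/C1=C/C(=O)OCC | intermediate
13 | alkene isomer of 12 with the ester cis to C9 | CC(C)(C)[Si](C)(C)O[C@H]1C[C@](C)([C@@H]2[C@@H](OC(C)=O)CC(O[Si](C(C)C)(C(C)C)C(C)C)=C2)C(O)/C1=C\C(=O)OCC | intermediate
14 | bicyclic butenolide: lactone O10–C11(=O)–C12H=C13 fused to ring A at C9–C13, C9–H (either epimer), C1 OTBS, ring C TIPS enol ether, C5 OAc | CC(C)(C)[Si](C)(C)O[C@H]1C[C@](C)([C@@H]3[C@@H](OC(C)=O)CC(O[Si](C(C)C)(C(C)C)C(C)C)=C3)C2OC(=O)C=C12 | intermediate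
15 | C12-hydroxymethyl lactone, drawn as the C9=C13 tautomer with C12–H (either tautomer serves in step 10) | CC(C)(C)[Si](C)(C)O[C@H]1C[C@](C)([C@@H]3[C@@H](OC(C)=O)CC(O[Si](C(C)C)(C(C)C)C(C)C)=C3)C2=C1C(CO)C(=O)O2 | intermediate
16 | key-step substrate: ring A-fused 2-(triisopropylsilyloxy)furan (C11 OTIPS, C12 CH2OTIPS), C1 OTBS, C3 bearing methyl and the ring C TIPS enol ether (C7=C8, C5 OAc); C1, C3, C4, C5 as in 23 | CC(C)(C)[Si](C)(C)O[C@H]1C[C@](C)([C@@H]3[C@@H](OC(C)=O)CC(O[Si](C(C)C)(C(C)C)C(C)C)=C3)c2oc(O[Si](C(C)C)(C(C)C)C(C)C)c(CO[Si](C(C)C)(C(C)C)C(C)C)c12 | intermediate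
17 | tetracyclic C7 ketone: rings A–D as in 23, C1 OTBS, C5 OAc, C14 OTIPS, rings A and C syn on ring B | CC(C)(C)[Si](C)(C)O[C@H]1C[C@]2(C)[C@@H]3[C@@H](OC(C)=O)CC(=O)[C@@H]3[C@@]23OC(=O)C(CO[Si](C(C)C)(C(C)C)C(C)C)=C13 | intermediate
18 | C7 exocyclic methylene analogue of 17 | CC(C)(C)[Si](C)(C)O[C@H]1C[C@]2(C)[C@@H]3[C@@H](OC(C)=O)CC(=C)[C@@H]3[C@@]23OC(=O)C(CO[Si](C(C)C)(C(C)C)C(C)C)=C13 | intermediate
19 | C7 tertiary alcohol: methyl carbinol with OH on the convex face (cis to H8 and C5 OAc), C1 OTBS, C14 OTIPS | CC(C)(C)[Si](C)(C)O[C@H]1C[C@]2(C)[C@@H]3[C@@H](OC(C)=O)C[C@@](C)(O)[C@@H]3[C@@]23OC(=O)C(CO[Si](C(C)C)(C(C)C)C(C)C)=C13 | intermediate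
20 | triol: 19 with free hydroxyls at C1 and C14 | O[C@H]1C[C@]2(C)[C@@H]3[C@@H](OC(C)=O)C[C@@](C)(O)[C@@H]3[C@@]23OC(=O)C(CO)=C13 | intermediate
21 | C14 acetate of 20 (C1 and C7 hydroxyls free) | O[C@H]1C[C@]2(C)[C@@H]3[C@@H](OC(C)=O)C[C@@](C)(O)[C@@H]3[C@@]23OC(=O)C(COC(C)=O)=C13 | intermediate
22 | tigloyl chloride, (E)-2-methylbut-2-enoyl chloride | C/C=C(\C)C(Cl)=O | starting material
23 | CNP0210373.1 | C/C=C(\C)C(=O)O[C@H]1C[C@]2(C)[C@@H]3[C@@H](OC(C)=O)C[C@@](C)(O)[C@@H]3[C@@]23OC(=O)C(COC(C)=O)=C13 | target

Total step count: 16
Longest linear sequence: 15 steps (3 to 23, steps 2–16); ring C enters after one step from 1.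

Steps most likely to fail
1. Step 11: the four-membered ring may close too slowly or reopen before the silyl groups are lost, so that methanol adds to C9 of the radical cation or two molecules couple. The fallback sets out from 16 and comes back at 17. Compound 16 is electrolysed on purpose in neat methanol (same cell, LiClO4, 2,6-lutidine), a known anodic alkoxylation of an oxyfuran, which gives the gamma-methoxy butenolide F1 with the ring C enol ether untouched. Me3SiOTf in CH2Cl2 at −78 °C then ionises the C9 methoxy group to the lactone-stabilised oxocarbenium ion, and the C8 enol ether captures it in an intramolecular Mukaiyama-type addition, a closed-shell closure that ends with loss of the silyl group and gives 17.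
2. Step 5: 1,3-induction from the C1 silyloxy group may discriminate the faces of C3 poorly, and the crowded pair may react slowly. The fallback sets out from 5 and comes back at 7. RhCl(PPh3)3-catalysed 1,4-hydrosilylation of 5 with PhMe2SiH gives the dimethylphenylsilyl enol ether F2. MeLi in THF at 0 °C cleaves it to the regiodefined lithium enolate, which adds to 2 at −78 °C through a closed, lithium-bridged transition state, an anionic Michael addition with a different topology from the open Lewis acid pathway. iPr3SiOTf traps the ring C enolate in the cold as 7.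
3. Step 13: the tertiary C7 radical sits next to the cyclobutane and may cleave the C8–C9 bond, which would give a radical at C9 stabilised by O10 and the butenolide, before dioxygen captures it. The fallback sets out from 18 and comes back at 19. mCPBA with NaHCO3 in CH2Cl2 epoxidises the exocyclic alkene from the convex face to the spiro-epoxide F3. LiI in THF opens it at the CH2 terminus to the iodohydrin F4. Bu3SnH with AIBN in toluene at 80 °C reduces the C–I bond through a primary radical that has no ring-opening path and gives 19 with the oxygen on the convex face.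

Further compounds
F1 | step 11 | gamma-methoxy butenolide: 16 with C9 bearing OMe and O10, C11 carbonyl, C12=C13, ring C TIPS enol ether intact (C9 epimers) | CC(C)(C)[Si](C)(C)O[C@H]1C[C@](C)([C@@H]3[C@@H](OC(C)=O)CC(O[Si](C(C)C)(C(C)C)C(C)C)=C3)C2(OC)OC(=O)C(CO[Si](C(C)C)(C(C)C)C(C)C)=C12
F2 | step 5 | (4S)-4-(tert-butyldimethylsilyloxy)-1-(dimethylphenylsilyloxy)-2-methylcyclopent-1-ene | CC1=C(O[Si](C)(C)c2ccccc2)C[C@@H](O[Si](C)(C)C(C)(C)C)C1
F3 | step 13 | C7 spiro-epoxide of 18, oxygen on the convex face | CC(C)(C)[Si](C)(C)O[C@H]1C[C@]2(C)[C@@H]3[C@@H](OC(C)=O)C[C@]4(CO4)[C@@H]3[C@@]23OC(=O)C(CO[Si](C(C)C)(C(C)C)C(C)C)=C13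
F4 | step 13 | iodohydrin: 19 with CH2I in place of the C7 methyl group | CC(C)(C)[Si](C)(C)O[C@H]1C[C@]2(C)[C@@H]3[C@@H](OC(C)=O)C[C@@](CI)(O)[C@@H]3[C@@]23OC(=O)C(CO[Si](C(C)C)(C(C)C)C(C)C)=C13
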